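## The problem

Compound 17 is a 7,9'-epoxylignan: an oxolane (O1, C2–C5) carrying the 3,4,5-trimethoxyphenyl ring A on C2, a hydroxymethyl group (C6) on C3 and the 3,4-dimethoxybenzyl group (C7, ring B) on C4. Three contiguous stereocentres have to be set, C2 (R), C3 (S) and C4 (S): the aryl group is trans to the hydroxymethyl group, which is cis to the benzyl group. C3 and C4 cannot be corrected once made, and their cis relation is the more crowded one on the oxolane, so it must come from a kinetically controlled step before the ring exists. C2 is different: it is benzylic and ether-bearing, can be ionised reversibly, and can therefore be set last under the control of C3 and C4. That same lability is the main hazard, because acid can reopen the ring at C2 and let ring B capture the cation as an aryltetralin; the benzylic C2–O bond is also open to hydrogenolysis, and both electron-rich rings rule out electrophilic halogen sources and strong oxidants. The two aryl groups differ, so they must enter in separate bond-forming events. The enabling feature is the chain C6–C3–C4–C5, a four-carbon unit oxygenated at both ends: it is the skeleton of a butenolide with C5 as carbonyl, C4 as α-carbon, C3 as β-carbon and C6 as the γ-acetal carbon, so C2 can be attached to C3 as an acyl-anion equivalent and C7 to C4 as an electrophile. Because C3 changes its ring neighbour (C6 in the lactone, C2 in the oxolane), the easily made trans α,β-lactone becomes the required 3,4-cis oxolane.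

## Retrosynthesis

**O1–C2.** The last bond to be made is O1–C2, and cutting it opens 17 to triol 15, in which C2 is a benzylic carbinol of either configuration. The neighbouring cut, O1–C5, would require the two primary hydroxyls on C5 and C6 to be told apart and C2 to be made as a single carbinol epimer. With O1–C2 only C2 can ionise (cation 16), and only the C5 hydroxyl reaches it through a five-membered transition state, since the C6 hydroxyl would give an oxetane. The C2 configuration is then dictated by C3 and C4, because the other epimer is the all-cis oxolane. The forward step must be a mild acid-catalysed SN1 etherification, stopped before ring B can intervene.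

**Reduction level.** Triol 15 is three reductions away from keto lactone 14: the C2 ketone, the C5 lactone carbonyl and the C6 acetal carbon all end as alcohols, and reduction of the acetal carbon also releases the auxiliary alcohol 4. No skeletal bond is cut, but the problem becomes much simpler. Compound 14 holds only the two fixed centres C3 and C4 plus the auxiliary acetal centre, and C2 needs no control at this stage.

**Carbonyl unmasking.** The C2 carbonyl of 14 is revealed from the 1,3-dithiane of 13. The dithiane is what allows C2 to react as a nucleophile; the forward step must remove it without harming the acetal or the electron-rich rings.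

**C2–C3 and C4–C7 (key disconnection).** Adduct 13 is cut at both bonds flanking C3–C4, giving dithiane 8, butenolide 6 and bromide 10. An aldol or alkylation on a preformed β-benzyl lactone would need that lactone as a single enantiomer first; here the two different aryl units are attached to a four-carbon core that brings its own removable stereocontrol. All three precursors are one or two steps from bulk chemicals. The forward reaction must add the lithiated dithiane 11 in a 1,4 sense anti to the menthyloxy group, and alkylate enolate 12 anti to the new dithianyl group.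

**Building blocks.** Butenolide 6 is the (+)-menthyl acetal of hydroxybutenolide 3, cut at the exocyclic acetal C–O bond; 3 is the singlet-oxygen product of furfural 1 by way of endoperoxide 2. The acetal centre is labile under acid, so the forward step can drain epimer 5 into crystalline 6. Dithiane 8 comes from aldehyde 7 by thioacetalisation and bromide 10 from alcohol 9 by bromination.

## Roads not taken

**Alternative 1:** The cut is C4–C5. The phenylselenomethyl ether A1 of a (1R,2S)-homopropargylic alcohol would be treated with Bu3SnH and AIBN (azobisisobutyronitrile). The resulting alkoxymethyl radical on O1 would close 5-exo-dig onto alkyne carbon C4 and give the 4-benzylidene oxolane A2; hydrogenation of the exocyclic alkene and desilylation would finish.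
- Merits: C2 and C3 are configured before the ring forms and are never ionised, so no acid step threatens the benzylic ether. The radical closure tolerates both arenes and joins the two aryl halves convergently. In freedom from cationic chemistry at C2 this road is better than the chosen plan.
- Weak points: the C2/C3 pair in A1 must be made by separate asymmetric chemistry, which costs several steps. C4 is set only at the end by hydrogenation, which depends on facial selectivity and exposes the benzylic C2–O bond to hydrogenolysis. Stoichiometric tin and selenium reagents are needed.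
- Comparison: the chosen plan sets C3 and C4 together in one step from a crystalline chiral template, uses no late hydrogenation, and is markedly shorter.

**Alternative 2:** The cut is O1–C2, as in the chosen endgame, but made oxidatively. DDQ would oxidise the 4-hydroxy-3,5-dimethoxybenzyl group of the (2S,3S)-diol A3 to a para-quinone methide, and the C5 hydroxyl would add 5-exo to give phenol A4; O-methylation would then give the target.
- Merits: the closure is biomimetic and needs no ketone, no dithiane hydrolysis and no Brønsted acid, and the phenol directs DDQ to the correct benzylic position. As a ring-closing step it is at least as good as the chosen one and probably more reliably trans-selective.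
- Weak points: the target carries no free phenol, so a protecting group must be carried, removed and replaced by methyl. DDQ can over-oxidise the product or attack the dimethoxybenzyl position, and the quinone methide can also be captured by ring B. A3 must itself be made enantioselectively with two different aryl groups, most simply by the same butenolide chemistry, so the road solves the closure and not the C3/C4 problem.
- Comparison: the chosen plan carries the fully methylated aryl group from a commercial aldehyde, needs no oxidant in the presence of two electron-rich rings and saves the protecting-group steps. The quinone methide closure is kept as the fallback for its last step.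

**Alternative 3:** The cut is O1–C5. Rh2(OAc)4 (divalent rhodium) would decompose the diazoketone A5 and the carbenoid carbon C5 would insert into the O–H bond of the C2 hydroxyl, giving the 4-oxo oxolane A6. Ring B would then be added by olefination of the C4 ketone, hydrogenation and desilylation.
- Merits: the ring closes without touching C2, the rhodium is catalytic, and the C4 ketone allows ring B to be varied late. For analogue work this is better than the chosen plan.
- Weak points: in A6 the C3 centre is α to the ketone and carries a β-silyloxy group, so epimerisation and β-elimination both threaten it. A5 requires activation of a β-hydroxy acid and a diazomethane homologation with the hydroxyl free for the insertion. C4 is again set by a late hydrogenation next to a benzylic ether, and the sequence is several steps longer.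
- Comparison: the chosen plan forms C3 and C4 in one step with both substituents in place and never makes C3 enolisable with a β-leaving group outside one short-lived ketone stage.

Key step: step 5

Remark on the chemistry: of the two acetal epimers formed from 3 and (+)-menthol, the (5S) epimer 6 is taken to be the crystalline one, because it is the mirror image of the crystalline (5R) epimer formed with (−)-menthol.

## Route

Step 1
Reactants: 1 furfural
Product: 3 5-hydroxyfuran-2(5H)-one (racemic), via furan endoperoxide 2 (not isolated)
Conditions: O2, hν, rose bengal (tetrachlorotetraiodofluorescein disodium salt, cat.), MeOH, rt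
Reagents that add atoms: oxygen, O=O
Why: Sensitised singlet-oxygen [4+2] cycloaddition to the furan gives endoperoxide 2; methanol adds to the formyl group and fragmentation expels methyl formate, leaving the γ-hydroxybutenolide. This photo-oxygenation of furfural is a standard preparation, and the C5 centre formed is racemic and equilibrating.

Step 2
Reactants: 3 5-hydroxyfuran-2(5H)-one, 4 (+)-menthol [(1S,2R,5S)-2-isopropyl-5-methylcyclohexanol]
Product: 6 (5S)-5-{[(1S,2R,5S)-2-isopropyl-5-methylcyclohexyl]oxy}furan-2(5H)-one, via 5R acetal epimer 5 (not isolated)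
Conditions: neat, 100 °C; crystallise from petroleum ether, −20 °C; mother liquor, camphor-10-sulfonic acid (cat.), recrystallise
Reagents that add atoms: none
Why: Acetalisation of the cyclic hemiacetal through the furanone oxocarbenium ion gives both C5 epimers. Acid keeps the acetal centre equilibrating while 6 crystallises, so epimer 5 is drained into 6 (crystallisation-induced diastereomer transformation) and C5 is set as S.

Step 3
Reactants: 7 3,4,5-trimethoxybenzaldehyde
Product: 8 2-(3,4,5-trimethoxyphenyl)-1,3-dithiane
Conditions: HS(CH2)3SH, BF3·OEt2 (cat.), CH2Cl2, 0 °C to rt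
Reagents that add atoms: propane-1,3-dithiol, SCCCS
Why: Lewis acid-catalysed dithioacetalisation of an aromatic aldehyde; no stereocentre is formed.

Step 4
Reactants: 9 3,4-dimethoxybenzyl alcohol
Product: 10 4-(bromomethyl)-1,2-dimethoxybenzene
Conditions: PBr3, Et2O, 0 °C; used at once
Reagents that add atoms: phosphorus tribromide, BrP(Br)Br
Why: Bromination of a benzylic alcohol through its phosphite ester; the electron-rich bromide stores poorly and is therefore made just before step 5.

Step 5
Reactants: 8 2-(3,4,5-trimethoxyphenyl)-1,3-dithiane, 6 (5S)-5-(d-menthyloxy)furan-2(5H)-one, 10 4-(bromomethyl)-1,2-dimethoxybenzene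
Product: 13 (3S,4S,5S)-3-(3,4-dimethoxybenzyl)-5-{[(1S,2R,5S)-2-isopropyl-5-methylcyclohexyl]oxy}-4-[2-(3,4,5-trimethoxyphenyl)-1,3-dithian-2-yl]oxolan-2-one, via 2-lithio dithiane 11 (not isolated), via lithium lactone enolate 12 (not isolated)
Conditions: n-BuLi, THF, −78 °C; then 6, −78 °C; then 10, TMEDA, −78 °C to rt
Reagents that add atoms: none
Why: n-BuLi removes the C2 proton of 8 to give the aryl-stabilised carbanion 11, which adds to the β-carbon of butenolide 6 in a Michael addition to give lithium enolate 12; 12 is then C-benzylated by bromide 10 in an SN2 step. The closest known reaction type is the three-component conjugate addition and enolate alkylation of 2-aryl-2-lithio-1,3-dithianes on butenolides, established for 5-alkoxyfuran-2(5H)-ones with benzylic bromides. No ring is closed; the lactone of 6 serves only as a template. The β-centre (C3 of the target) is controlled by the acetal carbon, the bulky nucleophile entering the face anti to the menthyloxy group. The α-centre (C4 of the target) is controlled by the new C3 substituent, whose quaternary dithianyl group shields one enolate face so that the benzyl group enters trans to it. The step needs 1,4- over 1,2-addition, which the soft delocalised aryl dithiane anion and the unhindered β-carbon at −78 °C should secure, and C- over O-alkylation, which the lithium enolate, TMEDA and a reactive benzylic bromide should secure. Since 6 is a single enantiomer, both centres are fixed in the absolute sense as well.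

Step 6
Reactants: 13 the dithiane adduct
Product: 14 (3S,4S,5S)-3-(3,4-dimethoxybenzyl)-5-{[(1S,2R,5S)-2-isopropyl-5-methylcyclohexyl]oxy}-4-(3,4,5-trimethoxybenzoyl)oxolan-2-one
Conditions: HgO, BF3·OEt2, THF/H2O, rt
Reagents that add atoms: water, O
Why: Thiophile-assisted hydrolysis of the dithiane (the unmasking half of dithiane umpolung) frees the aryl ketone without halogenating or oxidising agents that would attack the electron-rich rings. C3 becomes α to a ketone, but its trans,trans arrangement is the preferred one; the β-acyloxy ketone is kept away from base and reduced promptly.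

Step 7
Reactants: 14 the keto lactone
Product: 15 (2S,3S)-2-(3,4-dimethoxybenzyl)-3-[hydroxy(3,4,5-trimethoxyphenyl)methyl]butane-1,4-diol (both carbinol epimers)
Conditions: LiAlH4, THF, 0 °C to reflux; aq. NaOH work-up
Reagents that add atoms: none
Why: Hydride reduces the ketone and opens the lactone; the resulting menthyl hemiacetal alkoxide collapses to the aldehyde, which is reduced in turn, so C5 and C6 both become CH2OH and (+)-menthol is released for recovery. The carbinol centre forms as a mixture, which step 8 erases.

Step 8
Reactants: 15 the triol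
Product: 17 [(2R,3S,4S)-4-(3,4-dimethoxybenzyl)-2-(3,4,5-trimethoxyphenyl)oxolan-3-yl]methanol, via C2 benzylic cation 16 (not isolated)
Conditions: TsOH·H2O (cat.), CH2Cl2, 0 °C to rt; NaHCO3 quench at full conversion
Reagents that add atoms: none
Why: Acid-catalysed SN1 cycloetherification: both carbinol epimers ionise to the same para-methoxy-stabilised cation 16, and the C5 hydroxyl captures it 5-exo, the C6 hydroxyl being able to form only an oxetane. C2 is set as R because the aryl group closes trans to the C3 hydroxymethyl group; the alternative is the all-cis oxolane, and any of it formed can re-ionise and correct itself.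

## Compound list

1 | furfural | O=Cc1ccco1 | starting material
2 | furfural 2,5-endoperoxide (2,3,7-trioxabicyclo[2.2.1]hept-5-ene-1-carbaldehyde) | O=CC12OOC(C=C1)O2 | intermediate (not isolated)
3 | 5-hydroxyfuran-2(5H)-one (racemic) | O=C1C=CC(O)O1 | intermediate
4 | (+)-menthol, (1S,2R,5S)-2-isopropyl-5-methylcyclohexanol | CC(C)[C@H]1CC[C@H](C)C[C@@H]1O | starting material
5 | (5R)-5-{[(1S,2R,5S)-2-isopropyl-5-methylcyclohexyl]oxy}furan-2(5H)-one | O=C1C=C[C@H](O[C@H]2C[C@@H](C)CC[C@@H]2C(C)C)O1 | intermediate (not isolated)
6 | (5S)-5-{[(1S,2R,5S)-2-isopropyl-5-methylcyclohexyl]oxy}furan-2(5H)-one | O=C1C=C[C@@H](O[C@H]2C[C@@H](C)CC[C@@H]2C(C)C)O1 | intermediate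
7 | 3,4,5-trimethoxybenzaldehyde | COc1cc(C=O)cc(OC)c1OC | starting material
8 | 2-(3,4,5-trimethoxyphenyl)-1,3-dithiane | COc1cc(C2SCCCS2)cc(OC)c1OC | intermediate
9 | 3,4-dimethoxybenzyl alcohol | COc1ccc(CO)cc1OC | starting material
10 | 4-(bromomethyl)-1,2-dimethoxybenzene | COc1ccc(CBr)cc1OC | intermediate
11 | 2-lithio-2-(3,4,5-trimethoxyphenyl)-1,3-dithiane | COc1cc(C2([Li])SCCCS2)cc(OC)c1OC | intermediate (not isolated)
12 | lithium (4S,5S)-5-(d-menthyloxy)-4-[2-(3,4,5-trimethoxyphenyl)-1,3-dithian-2-yl]-4,5-dihydrofuran-2-olate | [Li]OC1=C[C@H](C2(SCCCS2)c2cc(OC)c(OC)c(OC)c2)[C@@H](O[C@H]2C[C@@H](C)CC[C@@H]2C(C)C)O1 | intermediate (not isolated)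
13 | (3S,4S,5S)-3-(3,4-dimethoxybenzyl)-5-{[(1S,2R,5S)-2-isopropyl-5-methylcyclohexyl]oxy}-4-[2-(3,4,5-trimethoxyphenyl)-1,3-dithian-2-yl]oxolan-2-one | COc1ccc(C[C@@H]2C(=O)O[C@H](O[C@H]3C[C@@H](C)CC[C@@H]3C(C)C)[C@H]2C2(SCCCS2)c2cc(OC)c(OC)c(OC)c2)cc1OC | intermediate
14 | (3S,4S,5S)-3-(3,4-dimethoxybenzyl)-5-{[(1S,2R,5S)-2-isopropyl-5-methylcyclohexyl]oxy}-4-(3,4,5-trimethoxybenzoyl)oxolan-2-one | COc1ccc(C[C@@H]2C(=O)O[C@H](O[C@H]3C[C@@H](C)CC[C@@H]3C(C)C)[C@H]2C(=O)c2cc(OC)c(OC)c(OC)c2)cc1OC | intermediate
15 | (2S,3S)-2-(3,4-dimethoxybenzyl)-3-[hydroxy(3,4,5-trimethoxyphenyl)methyl]butane-1,4-diol (carbinol epimers) | COc1ccc(C[C@H](CO)[C@@H](CO)C(O)c2cc(OC)c(OC)c(OC)c2)cc1OC | intermediate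
16 | C2 benzylic carbocation of triol 15 | COc1ccc(C[C@H](CO)[C@@H](CO)[CH+]c2cc(OC)c(OC)c(OC)c2)cc1OC | intermediate (not isolated)
17 | [(2R,3S,4S)-4-(3,4-dimethoxybenzyl)-2-(3,4,5-trimethoxyphenyl)oxolan-3-yl]methanol | COc1ccc(C[C@@H]2CO[C@@H](c3cc(OC)c(OC)c(OC)c3)[C@@H]2CO)cc1OC | target

## Step count and risks

Total step count: 8. Longest linear sequence: 6 (steps 1, 2, 5, 6, 7, 8).

**Step 5 (key step).**
- Risk: incomplete capture of the hindered enolate 12, which then ends as the protonated, unbenzylated adduct. Bromide 10 may also be consumed by residual 11, and some 1,2-addition to the lactone carbonyl may occur.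
- Fallback: split the operation in two, setting out from 8 and 6. The conjugate addition is run alone and quenched with NH4Cl to isolate the Michael adduct (4S,5S)-5-(d-menthyloxy)-4-[2-(3,4,5-trimethoxyphenyl)-1,3-dithian-2-yl]oxolan-2-one F1. F1 is then re-enolised with LiN(iPr)2 in THF at −78 °C, in the absence of any dithiane anion, and alkylated with 10, again trans to the dithianyl group. This comes back to the route at 13.

**Step 8.**
- Risk: capture of cation 16 by ring B (Friedel–Crafts closure to an aryltetralin), which becomes the sink if the oxolane re-ionises under acid, together with incomplete trans selection at C2 if the reaction must be stopped early.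
- Fallback: move the closure to a para-quinone methide, which forms without strong acid. It sets out from 6 and 10 and uses commercial 4-(benzyloxy)-3,5-dimethoxybenzaldehyde in place of 7.
  - Thioacetalisation as in step 3 would give 2-[4-(benzyloxy)-3,5-dimethoxyphenyl]-1,3-dithiane F2.
  - The three-component coupling of F2 with 6 and 10 as in step 5 would give the adduct (3S,4S,5S)-4-{2-[4-(benzyloxy)-3,5-dimethoxyphenyl]-1,3-dithian-2-yl}-3-(3,4-dimethoxybenzyl)-5-(d-menthyloxy)oxolan-2-one F3.
  - HgO/BF3·OEt2 hydrolysis would give the ketone (3S,4S,5S)-4-[4-(benzyloxy)-3,5-dimethoxybenzoyl]-3-(3,4-dimethoxybenzyl)-5-(d-menthyloxy)oxolan-2-one F4.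
  - LiAlH4 reduction would give the benzyl-protected triol (2S,3S)-3-{[4-(benzyloxy)-3,5-dimethoxyphenyl](hydroxy)methyl}-2-(3,4-dimethoxybenzyl)butane-1,4-diol F5.
  - Hydrogenolysis (H2, Pd/C, EtOAc) would free the phenolic triol (2S,3S)-2-(3,4-dimethoxybenzyl)-3-[hydroxy(4-hydroxy-3,5-dimethoxyphenyl)methyl]butane-1,4-diol F6.
  - With a trace of pyridinium tosylate, F6 should lose water to the quinone methide and close 5-exo through the C5 hydroxyl, trans to the C3 substituent, to give 4-[(2R,3S,4S)-4-(3,4-dimethoxybenzyl)-3-(hydroxymethyl)oxolan-2-yl]-2,6-dimethoxyphenol F7 (the same compound as A4).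
  - MeI and K2CO3 in acetone would methylate the phenol only and come back to the route at 17.

**Step 6.**
- Risk: slow unmasking of a dithiane flanked by two branched carbons, loss or scrambling of the acetal centre under the Lewis acid, and β-elimination of the lactone carboxylate from the β-acyloxy ketone once it has formed.
- Fallback: reverse the order, setting out from 13. LiAlH4 would first reduce the lactone acetal with the dithiane intact, giving (2S,3S)-2-(3,4-dimethoxybenzyl)-3-[2-(3,4,5-trimethoxyphenyl)-1,3-dithian-2-yl]butane-1,4-diol F8. Alkylative hydrolysis (MeI, CaCO3, aqueous MeCN) would then give (2S,3S)-3-(3,4-dimethoxybenzyl)-4-hydroxy-2-(hydroxymethyl)-1-(3,4,5-trimethoxyphenyl)butan-1-one F9, which should exist largely as its five-membered cyclic hemiketal. NaBH4 in MeOH would reduce the open keto form and come back to the route at 15. No acetal or acyloxy leaving group is present when the ketone appears.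

## Further compounds

F1 | step 5 | (4S,5S)-5-(d-menthyloxy)-4-[2-(3,4,5-trimethoxyphenyl)-1,3-dithian-2-yl]oxolan-2-one | O=C1C[C@H](C2(SCCCS2)c2cc(OC)c(OC)c(OC)c2)[C@@H](O[C@H]2C[C@@H](C)CC[C@@H]2C(C)C)O1
F2 | step 8 | 2-[4-(benzyloxy)-3,5-dimethoxyphenyl]-1,3-dithiane | COc1cc(C2SCCCS2)cc(OC)c1OCc1ccccc1
F3 | step 8 | (3S,4S,5S)-4-{2-[4-(benzyloxy)-3,5-dimethoxyphenyl]-1,3-dithian-2-yl}-3-(3,4-dimethoxybenzyl)-5-(d-menthyloxy)oxolan-2-one | COc1ccc(C[C@@H]2C(=O)O[C@H](O[C@H]3C[C@@H](C)CC[C@@H]3C(C)C)[C@H]2C2(SCCCS2)c2cc(OC)c(OCc3ccccc3)c(OC)c2)cc1OC
F4 | step 8 | (3S,4S,5S)-4-[4-(benzyloxy)-3,5-dimethoxybenzoyl]-3-(3,4-dimethoxybenzyl)-5-(d-menthyloxy)oxolan-2-one | COc1ccc(C[C@@H]2C(=O)O[C@H](O[C@H]3C[C@@H](C)CC[C@@H]3C(C)C)[C@H]2C(=O)c2cc(OC)c(OCc3ccccc3)c(OC)c2)cc1OC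
F5 | step 8 | (2S,3S)-3-{[4-(benzyloxy)-3,5-dimethoxyphenyl](hydroxy)methyl}-2-(3,4-dimethoxybenzyl)butane-1,4-diol (carbinol epimers) | COc1ccc(C[C@H](CO)[C@@H](CO)C(O)c2cc(OC)c(OCc3ccccc3)c(OC)c2)cc1OC
F6 | step 8 | (2S,3S)-2-(3,4-dimethoxybenzyl)-3-[hydroxy(4-hydroxy-3,5-dimethoxyphenyl)methyl]butane-1,4-diol (carbinol epimers) | COc1ccc(C[C@H](CO)[C@@H](CO)C(O)c2cc(OC)c(O)c(OC)c2)cc1OC
F7 | step 8 | 4-[(2R,3S,4S)-4-(3,4-dimethoxybenzyl)-3-(hydroxymethyl)oxolan-2-yl]-2,6-dimethoxyphenol | COc1ccc(C[C@@H]2CO[C@@H](c3cc(OC)c(O)c(OC)c3)[C@@H]2CO)cc1OC
F8 | step 6 | (2S,3S)-2-(3,4-dimethoxybenzyl)-3-[2-(3,4,5-trimethoxyphenyl)-1,3-dithian-2-yl]butane-1,4-diol | COc1ccc(C[C@H](CO)[C@@H](CO)C2(SCCCS2)c2cc(OC)c(OC)c(OC)c2)cc1OC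
F9 | step 6 | (2S,3S)-3-(3,4-dimethoxybenzyl)-4-hydroxy-2-(hydroxymethyl)-1-(3,4,5-trimethoxyphenyl)butan-1-one | COc1ccc(C[C@H](CO)[C@@H](CO)C(=O)c2cc(OC)c(OC)c(OC)c2)cc1OC
A1 | alternative 1 | (1R,2S)-2-[(tert-butyldimethylsilyloxy)methyl]-4-(3,4-dimethoxyphenyl)-1-[(phenylselanyl)methoxy]-1-(3,4,5-trimethoxyphenyl)but-3-yne | COc1ccc(C#C[C@@H](CO[Si](C)(C)C(C)(C)C)[C@@H](OC[Se]c2ccccc2)c2cc(OC)c(OC)c(OC)c2)cc1OC
A2 | alternative 1 | tert-butyldimethylsilyl ether of [(2R,3S,E)-4-(3,4-dimethoxybenzylidene)-2-(3,4,5-trimethoxyphenyl)oxolan-3-yl]methanol | COc1ccc(/C=C2/CO[C@@H](c3cc(OC)c(OC)c(OC)c3)[C@@H]2CO[Si](C)(C)C(C)(C)C)cc1OC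
A3 | alternative 2 | (2S,3S)-2-(3,4-dimethoxybenzyl)-3-(4-hydroxy-3,5-dimethoxybenzyl)butane-1,4-diol | COc1ccc(C[C@H](CO)[C@@H](CO)Cc2cc(OC)c(O)c(OC)c2)cc1OC
A4 | alternative 2 | 4-[(2R,3S,4S)-4-(3,4-dimethoxybenzyl)-3-(hydroxymethyl)oxolan-2-yl]-2,6-dimethoxyphenol | COc1ccc(C[C@@H]2CO[C@@H](c3cc(OC)c(O)c(OC)c3)[C@@H]2CO)cc1OC
A5 | alternative 3 | (3S,4R)-1-diazo-4-hydroxy-4-(3,4,5-trimethoxyphenyl)-3-[(triisopropylsilyloxy)methyl]butan-2-one | [N-]=[N+]=CC(=O)[C@@H](CO[Si](C(C)C)(C(C)C)C(C)C)[C@@H](O)c1cc(OC)c(OC)c(OC)c1
A6 | alternative 3 | (4S,5R)-5-(3,4,5-trimethoxyphenyl)-4-[(triisopropylsilyloxy)methyl]oxolan-3-one | O=C1CO[C@@H](c2cc(OC)c(OC)c(OC)c2)[C@@H]1CO[Si](C(C)C)(C(C)C)C(C)C
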